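**Retrosynthetic overview**
1. Target 16 ⇐ diol 15 (double acetylation); the E side-chain allylic alcohol ⇐ terminal alkyne 12 by syn methylalumination/hydroxymethylation.
2. C7–O bond and C8=C9 alkene ⇐ [3,3]-sigmatropic 1,3-transposition of tertiary allylic alcohol 11 (key step; the oxygen stays on one face, so C7 is dictated by C9/C10).
3. 11 ⇐ bicyclic enone 7 + alkynyl Grignard 9 (1,2-addition anti to the angular methyl).
4. Ring A of 7 ⇐ acid-catalysed cation–olefin cyclisation of 1,6-diene 5 (the isopropenyl carbon becomes the gem-dimethyl carbon), then alkene hydrogenation.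
5. 5 ⇐ (S)-(+)-carvone 1 by two α′-alkylations (methyl, then allyl anti to isopropenyl). Ring B is bought; ring A is formed second.

Assumption: atom labels C1–C20 in the explanations follow labdane numbering of the target (C5/C10 ring fusion, C7 acetoxy carbon, C9 side-chain carbon); reagents without a compound number are commercial.

**Step 1**
Reactants: 1 (S)-(+)-carvone
Product: 3 (5S,6R)-2,6-dimethyl-5-(prop-1-en-2-yl)cyclohex-2-en-1-one (trans-6-methylcarvone; minor cis epimer carried along), via lithium dienolate 2 (not isolated)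
Conditions: LiN(i-Pr)2 (1.1 equiv), THF, −78 °C; MeI, −78 → 0 °C
Reagents that add atoms: iodomethane, CI
Why: Kinetic α′-deprotonation gives the cross-conjugated dienolate, which is C-methylated (enolate alkylation); the new centre is re-enolised in step 2, so its epimer ratio does not matter.

**Step 2**
Reactants: 3 trans-6-methylcarvone
Product: 5 (5R,6R)-2,6-dimethyl-6-(prop-2-en-1-yl)-5-(prop-1-en-2-yl)cyclohex-2-en-1-one (allyl trans to isopropenyl), via lithium enolate 4 (not isolated)
Conditions: LiN(i-Pr)2, THF, −78 °C; allyl bromide, DMPU, −78 °C → rt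
Reagents that add atoms: allyl bromide, C=CCBr
Why: Enolate alkylation in which A(1,2) strain holds the neighbouring isopropenyl group pseudo-axial, so allyl bromide enters anti to it and the quaternary centre (future C10) is set with methyl cis to the isopropenyl group.

**Step 3**
Reactants: 5 allyl methyl carvone
Product: 6 (4aR,8aR)-2,5,5,8a-tetramethyl-4a,5,8,8a-tetrahydronaphthalen-1(4H)-one (trans-fused; some ring A alkene regioisomer is expected)
Conditions: Bi(OTf)3 (5 mol %), MeNO2, rt → 50 °C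
Reagents that add atoms: none
Why: Acid-catalysed cation–olefin cycloisomerisation of the 1,6-diene: Markovnikov protonation of the isopropenyl group gives a tertiary cation that the allyl terminus attacks 6-endo through a chair with both arms equatorial (trans fusion fixed by C5 and C10), and proton loss gives the gem-dimethylcyclohexene; any regioisomeric ring A alkene converges in step 4.

**Step 4**
Reactants: 6 bicyclic dienone
Product: 7 (4aR,8aR)-2,5,5,8a-tetramethyl-4a,5,6,7,8,8a-hexahydronaphthalen-1(4H)-one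
Conditions: H2 (3 atm), RhCl(PPh3)3 (5 mol %), benzene–EtOH, rt
Reagents that add atoms: none
Why: Homogeneous hydrogenation reduces the cis-disubstituted ring A alkene much faster than the trisubstituted conjugated enone alkene; no stereocentre is touched.

**Step 5**
Reactants: 7 bicyclic enone; 8 (4-bromobut-1-yn-1-yl)trimethylsilane
Product: 11 (1R,4aR,8aR)-1-(but-3-yn-1-yl)-2,5,5,8a-tetramethyl-1,4,4a,5,6,7,8,8a-octahydronaphthalen-1-ol, via Grignard reagent 9 (not isolated), via silylalkyne carbinol 10 (not isolated)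
Conditions: 8, Mg, THF, rt; CeCl3, THF, −78 °C; 7, −78 → 0 °C; then MeOH, K2CO3, rt
Reagents that add atoms: none
Why: CeCl3-promoted Grignard 1,2-addition to the hindered enone (suppresses enolisation and reduction) occurs axially, anti to the axial angular methyl, so the C9 hydroxyl ends cis to that methyl; methanolic carbonate then cleaves the alkynyl C–Si bond.

**Step 6**
Reactants: 11 tertiary allylic alcohol
Product: 12 (2R,4aR,8aR)-4-(but-3-yn-1-yl)-3,4a,8,8-tetramethyl-1,2,4a,5,6,7,8,8a-octahydronaphthalen-2-ol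
Conditions: Ph3SiOReO3 (5 mol %), Et2O, −50 → 0 °C
Reagents that add atoms: none
Why: Rhenium-oxo-catalysed 1,3-transposition, a [3,3]-sigmatropic rearrangement of the allyl perrhenate ester, driven by the tetrasubstituted C8=C9 alkene and relief of the congested tertiary centre; it is suprafacial, so oxygen arrives at C7 on the face it left C9, cis to the angular methyl.

**Step 7**
Reactants: 12 alkynyl allylic alcohol
Product: 15 (2R,4aR,8aR)-4-[(3E)-5-hydroxy-3-methylpent-3-en-1-yl]-3,4a,8,8-tetramethyl-1,2,4a,5,6,7,8,8a-octahydronaphthalen-2-ol, via alkenylalane 13 (not isolated), via lithium alkenylalanate 14 (not isolated)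
Conditions: Me3Al (3 equiv), Cp2ZrCl2 (0.3 equiv), CH2Cl2, 0 °C → rt; evaporate; n-BuLi, THF–hexane, −78 °C; (CH2O)n, rt; aq NH4Cl
Reagents that add atoms: trimethylaluminium, C[Al](C)C; formaldehyde (as paraformaldehyde), C=O
Why: Negishi zirconium-catalysed carboalumination adds methyl and aluminium syn across the terminal alkyne (methyl to the internal carbon), and the derived alanate is hydroxymethylated with retention, giving only the E trisubstituted allylic alcohol; the C7 hydroxyl is carried as its aluminium alkoxide.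

**Step 8**
Reactants: 15 diol
Product: 16 (2R,4aR,8aR)-4-[(3E)-5-acetoxy-3-methylpent-3-en-1-yl]-3,4a,8,8-tetramethyl-1,2,4a,5,6,7,8,8a-octahydronaphthalen-2-yl acetate (target)
Conditions: Ac2O, pyridine, DMAP (cat.), CH2Cl2, rt
Reagents that add atoms: acetic anhydride, CC(=O)OC(C)=O
Why: DMAP-catalysed acylation of the primary and the secondary allylic hydroxyl under non-ionising conditions leaves all stereocentres and both alkenes unchanged.

**Compound list**
1 | (S)-(+)-carvone, (5S)-2-methyl-5-(prop-1-en-2-yl)cyclohex-2-en-1-one | CC1=CC[C@@H](CC1=O)C(C)=C | starting material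
2 | kinetic lithium dienolate of 1 (O–Li on the former carbonyl carbon, new C=C toward the α′ carbon, isopropenyl stereocentre unchanged) | CC1=CC[C@@H](C=C1O[Li])C(C)=C | intermediate
3 | (5S,6R)-2,6-dimethyl-5-(prop-1-en-2-yl)cyclohex-2-en-1-one (trans-6-methylcarvone) | CC1=CC[C@@H]([C@@H](C)C1=O)C(C)=C | intermediate
4 | lithium enolate of 3 (tetrasubstituted enolate C=C bearing the new methyl, isopropenyl stereocentre unchanged) | CC1=CC[C@@H](C(C)=C1O[Li])C(C)=C | intermediate
5 | (5R,6R)-2,6-dimethyl-6-(prop-2-en-1-yl)-5-(prop-1-en-2-yl)cyclohex-2-en-1-one (allyl trans, methyl cis to isopropenyl) | CC1=CC[C@@H]([C@@](C)(CC=C)C1=O)C(C)=C | intermediate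
6 | (4aR,8aR)-2,5,5,8a-tetramethyl-4a,5,8,8a-tetrahydronaphthalen-1(4H)-one (trans-fused) | CC1=CC[C@@H]2C(C)(C)C=CC[C@@]2(C)C1=O | intermediate
7 | (4aR,8aR)-2,5,5,8a-tetramethyl-4a,5,6,7,8,8a-hexahydronaphthalen-1(4H)-one | CC1=CC[C@@H]2C(C)(C)CCC[C@@]2(C)C1=O | intermediate
8 | (4-bromobut-1-yn-1-yl)trimethylsilane | C[Si](C)(C)C#CCCBr | starting material
9 | [4-(trimethylsilyl)but-3-yn-1-yl]magnesium bromide | C[Si](C)(C)C#CCC[Mg]Br | intermediate
10 | (1R,4aR,8aR)-2,5,5,8a-tetramethyl-1-[4-(trimethylsilyl)but-3-yn-1-yl]-1,4,4a,5,6,7,8,8a-octahydronaphthalen-1-ol | C[Si](C)(C)C#CCC[C@@]1(O)C(C)=CC[C@@H]2C(C)(C)CCC[C@@]12C | intermediate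
11 | (1R,4aR,8aR)-1-(but-3-yn-1-yl)-2,5,5,8a-tetramethyl-1,4,4a,5,6,7,8,8a-octahydronaphthalen-1-ol (OH cis to the angular methyl) | C#CCC[C@@]1(O)C(C)=CC[C@@H]2C(C)(C)CCC[C@@]12C | intermediate
12 | (2R,4aR,8aR)-4-(but-3-yn-1-yl)-3,4a,8,8-tetramethyl-1,2,4a,5,6,7,8,8a-octahydronaphthalen-2-ol (OH cis to the angular methyl) | C#CCCC1=C(C)[C@H](O)C[C@@H]2C(C)(C)CCC[C@@]12C | intermediate
13 | (E)-alkenyl(dimethyl)alane from 12 (Al on the terminal alkene carbon, cis to the new methyl; C7 oxygen as dimethylaluminium alkoxide) | C[Al](C)/C=C(\C)CCC1=C(C)[C@H](O[Al](C)C)C[C@@H]2C(C)(C)CCC[C@@]12C | intermediate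
14 | lithium butyl(dimethyl)alkenylalanate derived from 13 | [Li+].CCCC[Al-](C)(C)/C=C(\C)CCC1=C(C)[C@H](O[Al](C)C)C[C@@H]2C(C)(C)CCC[C@@]12C | intermediate
15 | (2R,4aR,8aR)-4-[(3E)-5-hydroxy-3-methylpent-3-en-1-yl]-3,4a,8,8-tetramethyl-1,2,4a,5,6,7,8,8a-octahydronaphthalen-2-ol | OC/C=C(\C)CCC1=C(C)[C@H](O)C[C@@H]2C(C)(C)CCC[C@@]12C | intermediate
16 | (2R,4aR,8aR)-4-[(3E)-5-acetoxy-3-methylpent-3-en-1-yl]-3,4a,8,8-tetramethyl-1,2,4a,5,6,7,8,8a-octahydronaphthalen-2-yl acetate | CC(=O)OC/C=C(\C)CCC1=C(C)[C@H](OC(C)=O)C[C@@H]2C(C)(C)CCC[C@@]12C | target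

**Totals**
Total step count: 8. Longest linear sequence: 8 steps (1 → 16); bromide 8 is bought.

**Steps most likely to fail**

Step 3 (cation–olefin ring A closure). The tertiary cation can lose a proton toward C5 (scrambling the bought stereocentre on re-protonation) or undergo hydride shifts, and the product alkene can re-ionise. The fallback is a radical ring closure that sets out from compound 3 and comes back at compound 7. Enolate 4 is alkylated with methyl 2-(bromomethyl)acrylate in place of allyl bromide, again anti to the isopropenyl group, to give methyl 2-{[(1R,6R)-1,3-dimethyl-2-oxo-6-(prop-1-en-2-yl)cyclohex-3-en-1-yl]methyl}prop-2-enoate F1. Fe(acac)3 and PhSiH3 in EtOH–ethylene glycol at 60 °C transfer a hydrogen atom to the isopropenyl group, and the tertiary radical closes 6-endo onto the acrylate terminus (Giese addition) to give methyl (4aR,8aR)-4,4,7,8a-tetramethyl-8-oxo-1,2,3,4,4a,5,8,8a-octahydronaphthalene-2-carboxylate F2. LiOH in THF–water gives (4aR,8aR)-4,4,7,8a-tetramethyl-8-oxo-1,2,3,4,4a,5,8,8a-octahydronaphthalene-2-carboxylic acid F3. Photocatalytic hydrodecarboxylation (9-mesityl-10-methylacridinium tetrafluoroborate, (PhS)2, i-Pr2NEt, trifluoroethanol, blue light) then gives 7, bypassing 5 and 6.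

Step 6 (rhenium-catalysed [3,3] transposition). The congested tertiary perrhenate may ionise, giving dienes by dehydration or a mixture of C7 epimers. The fallback sets out from compound 11 and comes back at compound 12. Pyridinium chlorochromate (C5H5NH)[CrO3Cl] in CH2Cl2 effects the oxidative transposition ([3,3] shift of the chromate ester, then oxidation) to (4aR,8aR)-4-(but-3-yn-1-yl)-3,4a,8,8-tetramethyl-4a,5,6,7,8,8a-hexahydronaphthalen-2(1H)-one F4. NaBH4 with CeCl3·7H2O in MeOH at −78 °C then delivers hydride axially to the enone carbonyl, giving the pseudo-equatorial alcohol cis to the angular methyl, which is 12; here C7 is set independently of the C9 carbinol configuration.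

Step 7 (late-stage carboalumination). The Lewis-acidic Me3Al/zirconocene system meets a free, ionisable allylic alkoxide, and the alanate trapping is operationally delicate. The fallback avoids organoaluminium chemistry, sets out from compound 7 and comes back at compound 16. 4-Bromo-2-methylbut-1-ene and Mg give (3-methylbut-3-en-1-yl)magnesium bromide F5, which adds to 7 with CeCl3 as in step 5 to give (1R,4aR,8aR)-2,5,5,8a-tetramethyl-1-(3-methylbut-3-en-1-yl)-1,4,4a,5,6,7,8,8a-octahydronaphthalen-1-ol F6. Ph3SiOReO3 transposition as in step 6 gives (2R,4aR,8aR)-3,4a,8,8-tetramethyl-4-(3-methylbut-3-en-1-yl)-1,2,4a,5,6,7,8,8a-octahydronaphthalen-2-ol F7, and Ac2O/pyridine/DMAP gives (2R,4aR,8aR)-3,4a,8,8-tetramethyl-4-(3-methylbut-3-en-1-yl)-1,2,4a,5,6,7,8,8a-octahydronaphthalen-2-yl acetate F8. Cross-metathesis of F8 with (Z)-but-2-ene-1,4-diyl diacetate using the second-generation Hoveyda–Grubbs catalyst (CH2Cl2, 40 °C) gives 16. The price is E/Z selectivity of only about 3:1 at the new alkene, so the Z isomer must be removed on AgNO3-impregnated silica.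

**Further compounds**
F1 | step 3 | methyl 2-{[(1R,6R)-1,3-dimethyl-2-oxo-6-(prop-1-en-2-yl)cyclohex-3-en-1-yl]methyl}prop-2-enoate | CC1=CC[C@@H]([C@@](C)(CC(=C)C(=O)OC)C1=O)C(C)=C
F2 | step 3 | methyl (4aR,8aR)-4,4,7,8a-tetramethyl-8-oxo-1,2,3,4,4a,5,8,8a-octahydronaphthalene-2-carboxylate (C2 epimers) | CC1=CC[C@@H]2C(C)(C)CC(C(=O)OC)C[C@@]2(C)C1=O
F3 | step 3 | (4aR,8aR)-4,4,7,8a-tetramethyl-8-oxo-1,2,3,4,4a,5,8,8a-octahydronaphthalene-2-carboxylic acid (C2 epimers) | CC1=CC[C@@H]2C(C)(C)CC(C(O)=O)C[C@@]2(C)C1=O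
F4 | step 6 | (4aR,8aR)-4-(but-3-yn-1-yl)-3,4a,8,8-tetramethyl-4a,5,6,7,8,8a-hexahydronaphthalen-2(1H)-one | C#CCCC1=C(C)C(=O)C[C@@H]2C(C)(C)CCC[C@@]12C
F5 | step 7 | (3-methylbut-3-en-1-yl)magnesium bromide | CC(=C)CC[Mg]Br
F6 | step 7 | (1R,4aR,8aR)-2,5,5,8a-tetramethyl-1-(3-methylbut-3-en-1-yl)-1,4,4a,5,6,7,8,8a-octahydronaphthalen-1-ol | CC(=C)CC[C@@]1(O)C(C)=CC[C@@H]2C(C)(C)CCC[C@@]12C
F7 | step 7 | (2R,4aR,8aR)-3,4a,8,8-tetramethyl-4-(3-methylbut-3-en-1-yl)-1,2,4a,5,6,7,8,8a-octahydronaphthalen-2-ol | CC(=C)CCC1=C(C)[C@H](O)C[C@@H]2C(C)(C)CCC[C@@]12C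
F8 | step 7 | (2R,4aR,8aR)-3,4a,8,8-tetramethyl-4-(3-methylbut-3-en-1-yl)-1,2,4a,5,6,7,8,8a-octahydronaphthalen-2-yl acetate | CC(=C)CCC1=C(C)[C@H](OC(C)=O)C[C@@H]2C(C)(C)CCC[C@@]12C
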